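**Retrosynthetic overview**
1. Feature: in the tetrahydrochromone half the C5–C8 carbocycle is a cyclohexene whose only alkene is C4a=C8a and whose O7 and O8 are cis, the pattern of an arene cis-dihydrodiol. C7–O and C8–O are therefore disconnected to O2 and bromobenzene by enzymatic dearomatisation, the C–Br carbon becoming C8a.
2. O6 (β) and O5 (α) come from anti epoxidation of the diene acetonide and hydroxide opening at allylic C5. A protecting-group exchange then leaves O5, O6 and O7 as TBS ethers and O8 as a TES ether.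
3. Pyranone of this half: C8a–Br to C8a–B to C8a=O, boron aldol at C4a with 5-phenylpent-2-ynal, oxidation, 6-endo-dig closure of O1–C2.
4. Last disconnection: the C6(aryl)–O8 bond, made by copper O-arylation of the free C8 hydroxyl with the trifluoroborate of 6-bromo-7-methoxy-2-(2-phenylethyl)chromone (from paeonol and ethyl 3-phenylpropanoate), followed by global desilylation.
5. Ring order: the carbocycle is the benzene ring of bromobenzene and is never closed; the aromatic chromone pyranone is closed in its own branch (step 16) and the pyranone of the tetrahydro half at step 13.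

Key step: step 1

Remark: ring carbons of every intermediate carry the numbers they will have in the tetrahydrochromone half (C4a, C5–C8, C8a); α is the face of O7 and O8, β the opposite face.

**Route**

Step 1
Reactants: 1 bromobenzene
Product: 2 (1S,2S)-3-bromocyclohexa-3,5-diene-1,2-diol
Conditions: E. coli JM109(pDTG601) whole cells expressing toluene dioxygenase, glucose feed, air, phosphate buffer pH 7, 30 °C; EtOAc extraction
Reagents that add atoms: dioxygen, O=O
Why: The Rieske non-haem iron dioxygenase binds O2 at its reduced mononuclear iron centre (divalent iron, electrons relayed from NADH through reductase, ferredoxin and the [2Fe–2S] cluster) and delivers both oxygen atoms to one face of the C2=C3 bond of bromobenzene, so the future C8–O and C7–O bonds form together and a cyclohexadiene is left. The closest known reaction type is the whole-cell toluene dioxygenase cis-dihydroxylation of halobenzenes and other monosubstituted benzenes. No ring is closed; the arene is dearomatised. Both new stereocentres, (1S,2S), are fixed by the enzyme pocket, which holds the bromine in one orientation and presents a single face of the ortho/meta bond to the iron-bound oxygen. The step needs 2,3-regioselectivity (diol ortho and meta to Br, so that the C–Br carbon becomes C8a) and one enantiomer; both come from the active site, the substrate only having to carry one medium-sized substituent. The diol is kept cold and near neutral pH and is used at once, because acid or heat would dehydrate it to bromophenols.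

Step 2
Reactants: 2 (1S,2S)-3-bromocyclohexa-3,5-diene-1,2-diol
Product: 3 (3aS,7aS)-4-bromo-2,2-dimethyl-3a,7a-dihydro-1,3-benzodioxole (7α,8α-acetonide)
Conditions: 2,2-dimethoxypropane, p-TsOH (cat.), acetone, rt
Reagents that add atoms: 2,2-dimethoxypropane, COC(C)(C)OC
Why: Acid-catalysed acetal exchange (transketalisation) closes the cis-fused dioxolane on the cis-diol faster than the diene can dehydrate, and neither stereocentre is touched.

Step 3
Reactants: 3 (3aS,7aS)-4-bromo-2,2-dimethyl-3a,7a-dihydro-1,3-benzodioxole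
Product: 4 5β,6β-epoxide of 3 (oxirane anti to the dioxolane; bromoalkene C4a=C8a kept)
Conditions: mCPBA, CH2Cl2, 0 °C → rt
Reagents that add atoms: mCPBA, OOC(=O)c1cccc(Cl)c1
Why: Prilezhaev epoxidation with a peracid takes the electron-richer C5=C6 alkene (C4a=C8a is deactivated by bromine) from the β face because the cis-fused dioxolane blocks the α face, which sets C6–O β (and, for the moment, C5–O β).

Step 4
Reactants: 4 5β,6β-epoxide of 3
Product: 5 (3aS,4R,5S,7aS)-7-bromo-2,2-dimethyl-3a,4,5,7a-tetrahydro-1,3-benzodioxole-4,5-diol (5α-OH and 6β-OH; 7α,8α-acetonide)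
Conditions: 10% aq. KOH, DMSO, 80 °C
Reagents that add atoms: water (delivered as hydroxide from KOH), O
Why: Hydrolytic opening of a vinyl oxirane by SN2 attack of hydroxide at the allylic carbon C5 with inversion (trans-diaxial opening) turns C5 into the 5α-alcohol trans to the 6β-alcohol, while the acetonide and the alkenyl bromide are inert to aqueous base.

Step 5
Reactants: 5 (3aS,4R,5S,7aS)-7-bromo-2,2-dimethyl-3a,4,5,7a-tetrahydro-1,3-benzodioxole-4,5-diol
Product: 6 5α,6β-bis(tert-butyldimethylsilyl) ether of 5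
Conditions: TBSOTf, 2,6-lutidine, CH2Cl2, 0 °C → rt
Reagents that add atoms: tert-butyldimethylsilyl triflate, CC(C)(C)[Si](C)(C)OS(=O)(=O)C(F)(F)F
Why: Silyl ether formation with the silyl triflate and a hindered pyridine base caps both hydroxyls of the hindered trans-diol, which the chloride would do only sluggishly, and no stereocentre is involved.

Step 6
Reactants: 6 5α,6β-bis(tert-butyldimethylsilyl) ether of 5
Product: 7 8a-bromo-5α,6β-bis(tert-butyldimethylsilyloxy)cyclohex-4a(8a)-ene-7α,8α-diol
Conditions: TFA/H2O (9:1), CH2Cl2, 0 °C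
Reagents that add atoms: none
Why: Acid-catalysed acetal hydrolysis cleaves the isopropylidene group at 0 °C faster than the two hindered secondary silyl ethers and releases the 7α,8α-diol with all ring C–O bonds intact.

Step 7
Reactants: 7 8a-bromo-5α,6β-bis(tert-butyldimethylsilyloxy)cyclohex-4a(8a)-ene-7α,8α-diol
Product: 8 8a-bromo-5α,6β,7α-tris(tert-butyldimethylsilyloxy)cyclohex-4a(8a)-en-8α-ol
Conditions: TBSCl (1.1 equiv), imidazole, DMF, 0 °C → rt
Reagents that add atoms: tert-butyldimethylsilyl chloride, CC(C)(C)[Si](C)(C)Cl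
Why: Regioselective monosilylation: since O5 and O7 are 1,3-cis the ring avoids the half-chair in which they would be syn-diaxial, so O7 is equatorial and remote from bromine whereas O8 is pseudoaxial and flanked by the C–Br carbon, and the bulky chlorosilane should therefore take O7, in line with the distal-hydroxyl selectivity of bulky silyl chlorides on arene cis-dihydrodiols.

Step 8
Reactants: 8 8a-bromo-5α,6β,7α-tris(tert-butyldimethylsilyloxy)cyclohex-4a(8a)-en-8α-ol
Product: 9 8α-triethylsilyl ether of 8
Conditions: TESOTf, 2,6-lutidine, CH2Cl2, −78 °C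
Reagents that add atoms: triethylsilyl triflate, CC[Si](CC)(CC)OS(=O)(=O)C(F)(F)F
Why: Silyl ether formation with the more reactive triethylsilyl triflate covers the remaining hindered allylic hydroxyl under non-basic conditions that exclude 1,2-silyl migration, and gives O8 a group that can later be removed beside three tert-butyldimethylsilyl ethers.

Step 9
Reactants: 9 8α-triethylsilyl ether of 8
Product: 10 pinacol alkenylboronate (9 with the 4,4,5,5-tetramethyl-1,3,2-dioxaborolan-2-yl group in place of Br at C8a)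
Conditions: B2pin2, PdCl2(PPh3)2 (cat.), PPh3, KOPh, toluene, 50 °C
Reagents that add atoms: bis(pinacolato)diboron, CC1(C)OB(OC1(C)C)B1OC(C)(C)C(C)(C)O1
Why: Miyaura borylation of an alkenyl bromide (oxidative addition of C8a–Br to zerovalent palladium, phenoxide-assisted transmetalation with B2pin2, reductive elimination) replaces bromine by boron with the alkene held at C4a=C8a, the mild phenoxide base sparing the silyl ethers.

Step 10
Reactants: 10 pinacol alkenylboronate
Product: 11 5α,6β,7α-tris(tert-butyldimethylsilyloxy)-8α-(triethylsilyloxy)cyclohexan-8a-one (C4a is CH2)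
Conditions: 30% aq. H2O2, NaHCO3, THF/H2O, 0 °C
Reagents that add atoms: hydrogen peroxide, OO
Why: Oxidation of the alkenyl C–B bond by hydroperoxide (1,2-migration of C8a from boron to oxygen) gives an enol borate that hydrolyses and tautomerises to the C8a ketone, C4a becoming a methylene so that no stereocentre is formed, and the bicarbonate buffer at 0 °C is mild enough to leave C8 and the β-silyloxy groups alone.

Step 11
Reactants: 12 4-phenyl-1-butyne
Product: 13 5-phenylpent-2-ynal
Conditions: n-BuLi, THF, −78 °C; DMF; inverse quench into aq. KH2PO4, 0 °C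
Reagents that add atoms: N,N-dimethylformamide, CN(C)C=O
Why: Formylation of the lithium acetylide with DMF followed by inverse quench into phosphate buffer liberates the ynal from its lithium hemiaminal without conjugate addition of the released dimethylamine.

Step 12
Reactants: 11 5α,6β,7α-tris(tert-butyldimethylsilyloxy)-8α-(triethylsilyloxy)cyclohexan-8a-one; 13 5-phenylpent-2-ynal
Product: 15 aldol adduct (11 carrying a 1-hydroxy-5-phenylpent-2-yn-1-yl group at C4a; mixture at C4a and the carbinol carbon), via dibutylboron enolate 14 (not isolated)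
Conditions: Bu2BOTf, i-Pr2NEt, CH2Cl2, −78 → 0 °C; 13, −78 °C; then pH 7 buffer, MeOH, 30% H2O2, 0 °C
Reagents that add atoms: dibutylboron triflate, CCCCB(CCCC)OS(=O)(=O)C(F)(F)F (its Bu2B group is held in 14 and lost on work-up)
Why: Boron aldol addition: soft enolisation with Bu2BOTf and a tertiary amine removes a proton from the C4a methylene and not from the silyloxy-bearing C8 methine, the covalent boron enolate does not expel the C5 silyloxy group, and it adds 1,2 to the ynal through a closed six-membered transition state, the two new stereocentres (C4a and the carbinol carbon) being left uncontrolled because both are erased in the next step.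

Step 13
Reactants: 15 aldol adduct
Product: 17 5α,6β,7α-tris(tert-butyldimethylsilyloxy)-8α-(triethylsilyloxy)-2-(2-phenylethyl)-5,6,7,8-tetrahydro-4H-chromen-4-one, via ynedione 16 (not isolated)
Conditions: Dess–Martin periodinane, NaHCO3, CH2Cl2, 0 °C; filter; Ph3PAuNTf2 (5 mol %), CH2Cl2, rt
Reagents that add atoms: none
Why: Dess–Martin oxidation of the propargylic alcohol gives the 2-alkynoyl ketone, whose C8a enol oxygen then adds to the β-carbon of the gold-activated ynone in a 6-endo-dig oxa-Michael cyclisation (favoured by the ring-closure rules and by the polarity of the ynone) that forms the O1–C2 bond of the 4-pyranone under non-basic conditions, so that the C5 silyloxy group is not eliminated and C4a becomes sp2.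

Step 14
Reactants: 17 5α,6β,7α-tris(tert-butyldimethylsilyloxy)-8α-(triethylsilyloxy)-2-(2-phenylethyl)-5,6,7,8-tetrahydro-4H-chromen-4-one
Product: 18 5α,6β,7α-tris(tert-butyldimethylsilyloxy)-8α-hydroxy-2-(2-phenylethyl)-5,6,7,8-tetrahydro-4H-chromen-4-one
Conditions: PPTS, MeOH/CH2Cl2, 0 °C
Reagents that add atoms: none
Why: Selective acid-catalysed methanolysis of a triethylsilyl ether, which is cleaved much faster than tert-butyldimethylsilyl ethers, frees O8 alone without breaking the C8–O bond.

Step 15
Reactants: 19 paeonol (1-(2-hydroxy-4-methoxyphenyl)ethanone)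
Product: 20 1-(5-bromo-2-hydroxy-4-methoxyphenyl)ethanone
Conditions: NBS, MeCN, 0 °C → rt
Reagents that add atoms: N-bromosuccinimide, BrN1C(=O)CCC1=O
Why: Electrophilic aromatic bromination occurs para to the phenol and ortho to the methoxy group (C5 of paeonol), the position between the two oxygens being more hindered.

Step 16
Reactants: 20 1-(5-bromo-2-hydroxy-4-methoxyphenyl)ethanone; 21 ethyl 3-phenylpropanoate
Product: 23 6-bromo-7-methoxy-2-(2-phenylethyl)-4H-chromen-4-one, via diketone 22 (not isolated)
Conditions: NaH, THF, reflux; then conc. HCl, AcOH, 80 °C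
Reagents that add atoms: none
Why: Crossed Claisen condensation of the ketone enolate of the phenoxide with the ester gives the 1,3-diketone, and acid then drives cyclodehydration of the phenol onto the distal carbonyl to close the aromatic 4-pyranone ring (classical 2-alkylchromone synthesis).

Step 17
Reactants: 23 6-bromo-7-methoxy-2-(2-phenylethyl)-4H-chromen-4-one
Product: 24 7-methoxy-2-(2-phenylethyl)-6-(4,4,5,5-tetramethyl-1,3,2-dioxaborolan-2-yl)-4H-chromen-4-one
Conditions: B2pin2, Pd(dppf)Cl2 (cat.), KOAc, 1,4-dioxane, 90 °C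
Reagents that add atoms: bis(pinacolato)diboron, CC1(C)OB(OC1(C)C)B1OC(C)(C)C(C)(C)O1
Why: Miyaura borylation of the aryl bromide (oxidative addition to zerovalent palladium, acetate-assisted transmetalation, reductive elimination) tolerates the chromone carbonyl and the ortho methoxy group.

Step 18
Reactants: 24 7-methoxy-2-(2-phenylethyl)-6-(4,4,5,5-tetramethyl-1,3,2-dioxaborolan-2-yl)-4H-chromen-4-one
Product: 25 potassium trifluoro[7-methoxy-4-oxo-2-(2-phenylethyl)-4H-chromen-6-yl]borate
Conditions: KHF2, MeOH/H2O, rt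
Reagents that add atoms: potassium hydrogen difluoride, [K+].[F-].F
Why: Fluoride exchange at boron with KHF2 converts the pinacol boronate into the crystalline potassium trifluoroborate, the aryl donor best suited to copper etherification of aliphatic alcohols.

Step 19
Reactants: 18 5α,6β,7α-tris(tert-butyldimethylsilyloxy)-8α-hydroxy-2-(2-phenylethyl)-5,6,7,8-tetrahydro-4H-chromen-4-one; 25 potassium trifluoro[7-methoxy-4-oxo-2-(2-phenylethyl)-4H-chromen-6-yl]borate
Product: 26 5α,6β,7α-tris(tert-butyldimethylsilyloxy)-8α-{[7-methoxy-4-oxo-2-(2-phenylethyl)-4H-chromen-6-yl]oxy}-2-(2-phenylethyl)-5,6,7,8-tetrahydro-4H-chromen-4-one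
Conditions: 25 (excess), Cu(OAc)2·H2O, DMAP, 4 Å MS, O2 (1 atm), CH2Cl2, rt
Reagents that add atoms: none
Why: Chan–Lam etherification: the aryl group passes from boron to divalent copper, the alkoxide of 18 binds, oxidation by O2 gives a trivalent copper aryl alkoxide and C(aryl)–O reductive elimination follows at room temperature without strong base, so that the enzyme-made C8–O bond and its configuration are kept and the neighbouring silyl ether does not migrate.

Step 20
Reactants: 26 5α,6β,7α-tris(tert-butyldimethylsilyloxy)-8α-{[7-methoxy-4-oxo-2-(2-phenylethyl)-4H-chromen-6-yl]oxy}-2-(2-phenylethyl)-5,6,7,8-tetrahydro-4H-chromen-4-one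
Product: 27 (5S,6R,7S,8S)-5,6,7-trihydroxy-8-{[7-methoxy-4-oxo-2-(2-phenylethyl)-4H-chromen-6-yl]oxy}-2-(2-phenylethyl)-5,6,7,8-tetrahydro-4H-chromen-4-one (CNP0125425.2)
Conditions: HF·pyridine, pyridine, THF, 0 °C → rt
Reagents that add atoms: none
Why: Fluoride-driven cleavage of the three Si–O bonds with pyridine-buffered HF·pyridine (desilylation) releases the 5,6,7-triol without acid strong enough to dehydrate the tetrahydrochromone or to cleave the C8 aryl ether, and no stereocentre is touched.

**Compound list**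

1 | bromobenzene | Brc1ccccc1 | starting material
2 | (1S,2S)-3-bromocyclohexa-3,5-diene-1,2-diol | O[C@@H]1C(Br)=CC=C[C@@H]1O | intermediate
3 | (3aS,7aS)-4-bromo-2,2-dimethyl-3a,7a-dihydro-1,3-benzodioxole | CC1(C)O[C@@H]2C(Br)=CC=C[C@@H]2O1 | intermediate
4 | 5β,6β-epoxide of 3 (oxirane anti to the dioxolane) | CC1(C)O[C@@H]2C(Br)=C[C@H]3O[C@H]3[C@@H]2O1 | intermediate
5 | (3aS,4R,5S,7aS)-7-bromo-2,2-dimethyl-3a,4,5,7a-tetrahydro-1,3-benzodioxole-4,5-diol | CC1(C)O[C@@H]2C(Br)=C[C@H](O)[C@@H](O)[C@@H]2O1 | intermediate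
6 | 5α,6β-bis(tert-butyldimethylsilyl) ether of 5 | CC1(C)O[C@@H]2C(Br)=C[C@H](O[Si](C)(C)C(C)(C)C)[C@@H](O[Si](C)(C)C(C)(C)C)[C@@H]2O1 | intermediate
7 | 8a-bromo-5α,6β-bis(tert-butyldimethylsilyloxy)cyclohex-4a(8a)-ene-7α,8α-diol | O[C@@H]1C(Br)=C[C@H](O[Si](C)(C)C(C)(C)C)[C@@H](O[Si](C)(C)C(C)(C)C)[C@@H]1O | intermediate
8 | 8a-bromo-5α,6β,7α-tris(tert-butyldimethylsilyloxy)cyclohex-4a(8a)-en-8α-ol | O[C@@H]1C(Br)=C[C@H](O[Si](C)(C)C(C)(C)C)[C@@H](O[Si](C)(C)C(C)(C)C)[C@@H]1O[Si](C)(C)C(C)(C)C | intermediate
9 | 8α-triethylsilyl ether of 8 | CC[Si](CC)(CC)O[C@@H]1C(Br)=C[C@H](O[Si](C)(C)C(C)(C)C)[C@@H](O[Si](C)(C)C(C)(C)C)[C@@H]1O[Si](C)(C)C(C)(C)C | intermediate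
10 | pinacol alkenylboronate (Bpin at C8a in place of Br of 9) | CC[Si](CC)(CC)O[C@@H]1C(B2OC(C)(C)C(C)(C)O2)=C[C@H](O[Si](C)(C)C(C)(C)C)[C@@H](O[Si](C)(C)C(C)(C)C)[C@@H]1O[Si](C)(C)C(C)(C)C | intermediate
11 | 5α,6β,7α-tris(tert-butyldimethylsilyloxy)-8α-(triethylsilyloxy)cyclohexan-8a-one | CC[Si](CC)(CC)O[C@@H]1C(=O)C[C@H](O[Si](C)(C)C(C)(C)C)[C@@H](O[Si](C)(C)C(C)(C)C)[C@@H]1O[Si](C)(C)C(C)(C)C | intermediate
12 | 4-phenyl-1-butyne | C#CCCc1ccccc1 | starting material
13 | 5-phenylpent-2-ynal | O=CC#CCCc1ccccc1 | intermediate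
14 | dibutylboron enolate of 11 (O–B at C8a, alkene C4a=C8a) | CC[Si](CC)(CC)O[C@@H]1C(OB(CCCC)CCCC)=C[C@H](O[Si](C)(C)C(C)(C)C)[C@@H](O[Si](C)(C)C(C)(C)C)[C@@H]1O[Si](C)(C)C(C)(C)C | intermediate (not isolated)
15 | aldol adduct: 11 with 1-hydroxy-5-phenylpent-2-yn-1-yl at C4a (mixture at C4a and carbinol carbon) | CC[Si](CC)(CC)O[C@@H]1C(=O)C(C(O)C#CCCc2ccccc2)[C@H](O[Si](C)(C)C(C)(C)C)[C@@H](O[Si](C)(C)C(C)(C)C)[C@@H]1O[Si](C)(C)C(C)(C)C | intermediate
16 | ynedione: 11 with 5-phenylpent-2-ynoyl at C4a (enolised) | CC[Si](CC)(CC)O[C@@H]1C(=O)C(C(=O)C#CCCc2ccccc2)[C@H](O[Si](C)(C)C(C)(C)C)[C@@H](O[Si](C)(C)C(C)(C)C)[C@@H]1O[Si](C)(C)C(C)(C)C | intermediate (not isolated)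
17 | 5α,6β,7α-tris(tert-butyldimethylsilyloxy)-8α-(triethylsilyloxy)-2-(2-phenylethyl)-5,6,7,8-tetrahydro-4H-chromen-4-one | CC[Si](CC)(CC)O[C@@H]1c2oc(CCc3ccccc3)cc(=O)c2[C@H](O[Si](C)(C)C(C)(C)C)[C@@H](O[Si](C)(C)C(C)(C)C)[C@@H]1O[Si](C)(C)C(C)(C)C | intermediate
18 | 5α,6β,7α-tris(tert-butyldimethylsilyloxy)-8α-hydroxy-2-(2-phenylethyl)-5,6,7,8-tetrahydro-4H-chromen-4-one | O[C@@H]1c2oc(CCc3ccccc3)cc(=O)c2[C@H](O[Si](C)(C)C(C)(C)C)[C@@H](O[Si](C)(C)C(C)(C)C)[C@@H]1O[Si](C)(C)C(C)(C)C | intermediate
19 | paeonol, 1-(2-hydroxy-4-methoxyphenyl)ethanone | CC(=O)c1ccc(OC)cc1O | starting material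
20 | 1-(5-bromo-2-hydroxy-4-methoxyphenyl)ethanone | CC(=O)c1cc(Br)c(OC)cc1O | intermediate
21 | ethyl 3-phenylpropanoate | CCOC(=O)CCc1ccccc1 | starting material
22 | 1-(5-bromo-2-hydroxy-4-methoxyphenyl)-5-phenylpentane-1,3-dione | O=C(CCc1ccccc1)CC(=O)c1cc(Br)c(OC)cc1O | intermediate (not isolated)
23 | 6-bromo-7-methoxy-2-(2-phenylethyl)-4H-chromen-4-one | COc1cc2oc(CCc3ccccc3)cc(=O)c2cc1Br | intermediate
24 | 7-methoxy-2-(2-phenylethyl)-6-(4,4,5,5-tetramethyl-1,3,2-dioxaborolan-2-yl)-4H-chromen-4-one | COc1cc2oc(CCc3ccccc3)cc(=O)c2cc1B1OC(C)(C)C(C)(C)O1 | intermediate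
25 | potassium trifluoro[7-methoxy-4-oxo-2-(2-phenylethyl)-4H-chromen-6-yl]borate | COc1cc2oc(CCc3ccccc3)cc(=O)c2cc1[B-](F)(F)F.[K+] | intermediate
26 | 5α,6β,7α-tris(tert-butyldimethylsilyloxy)-8α-{[7-methoxy-4-oxo-2-(2-phenylethyl)-4H-chromen-6-yl]oxy}-2-(2-phenylethyl)-5,6,7,8-tetrahydro-4H-chromen-4-one | COc1cc2oc(CCc3ccccc3)cc(=O)c2cc1O[C@@H]1c2oc(CCc3ccccc3)cc(=O)c2[C@H](O[Si](C)(C)C(C)(C)C)[C@@H](O[Si](C)(C)C(C)(C)C)[C@@H]1O[Si](C)(C)C(C)(C)C | intermediate
27 | (5S,6R,7S,8S)-5,6,7-trihydroxy-8-{[7-methoxy-4-oxo-2-(2-phenylethyl)-4H-chromen-6-yl]oxy}-2-(2-phenylethyl)-5,6,7,8-tetrahydro-4H-chromen-4-one | COc1cc2oc(CCc3ccccc3)cc(=O)c2cc1O[C@@H]1c2oc(CCc3ccccc3)cc(=O)c2[C@H](O)[C@@H](O)[C@@H]1O | target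

**Step count and risks**

Total steps: 20. Longest linear sequence: 15 steps (steps 1–10, 12–14, 19 and 20); the ynal branch has 1 step and the aryl branch 4 steps.

Steps most likely to fail:

1. Step 19 (copper etherification). At the hindered secondary C8 hydroxyl, transmetalation and reductive elimination at copper may be slower than protodeboronation or homocoupling of the aryl donor, so that the alcohol is recovered. Fallback: form the C8–O(aryl) bond from the other side by two Mitsunobu inversions. It sets out from 18: 4-nitrobenzoic acid, PPh3 and DIAD in toluene should give, with inversion, the 8β 4-nitrobenzoate F1, and NaN3 in MeOH at 40 °C should transesterify it to the 8β alcohol F2. Boronate 24 is oxidised (NaBO3·4H2O, THF/H2O) to 6-hydroxy-7-methoxy-2-(2-phenylethyl)-4H-chromen-4-one F3. F2 and F3 with PPh3 and DIAD should then give, by a second inversion, the 8α aryl ether, which is 26, where the route is rejoined. The ether oxygen is then the phenol oxygen; the configuration at C8 still derives from the enzymatic diol through the double inversion.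

2. Step 7 (monosilylation of the 7,8-diol). Discrimination between O7 and O8 may be poor, with silylation at O8 or at both oxygens. Fallback: let the stereoelectronic preference of orthoester hydrolysis, not relative nucleophilicity, choose the oxygen. It sets out from 7: trimethyl orthoacetate and PPTS (cat.) in CH2Cl2 should give the cyclic 7,8-orthoacetate F4. 80% aq. AcOH at rt should open it to the ester of the pseudoaxial oxygen, the 8-O-acetyl 7α-ol F5. TBSOTf and 2,6-lutidine at −40 °C should give the 7-O-silyl 8-O-acetate F6. DIBAL-H in CH2Cl2 at −78 °C removes the acetate without generating a free alkoxide next to the silyl ether and returns to the route at 8.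

3. Step 12 (boron aldol). Enolisation may go toward C8, the hindered ketone may enolise incompletely, or the enolate may lose the C5 silyloxy group by β-elimination. Fallback: make the C8a enolate regiospecifically from the alkenylboronate without any base. It sets out from 10: anhydrous trimethylamine N-oxide in CH2Cl2 at rt oxidises the C–B bond to the pinacol enol borate F7, which adds to ynal 13 in the same flask. Work-up with pH 7 buffer should give aldol adduct 15, where the route is rejoined.

**Further compounds**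

F1 | step 19 | 8β 4-nitrobenzoate of the 8-epimer of 18 | O=C(O[C@H]1c2oc(CCc3ccccc3)cc(=O)c2[C@H](O[Si](C)(C)C(C)(C)C)[C@@H](O[Si](C)(C)C(C)(C)C)[C@@H]1O[Si](C)(C)C(C)(C)C)c1ccc(cc1)[N+](=O)[O-]
F2 | step 19 | 5α,6β,7α-tris(tert-butyldimethylsilyloxy)-8β-hydroxy-2-(2-phenylethyl)-5,6,7,8-tetrahydro-4H-chromen-4-one | O[C@H]1c2oc(CCc3ccccc3)cc(=O)c2[C@H](O[Si](C)(C)C(C)(C)C)[C@@H](O[Si](C)(C)C(C)(C)C)[C@@H]1O[Si](C)(C)C(C)(C)C
F3 | step 19 | 6-hydroxy-7-methoxy-2-(2-phenylethyl)-4H-chromen-4-one | COc1cc2oc(CCc3ccccc3)cc(=O)c2cc1O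
F4 | step 7 | cyclic 7α,8α-(1-methoxyethylidene) orthoester of 7 (mixture at the orthoester carbon) | COC1(C)O[C@@H]2C(Br)=C[C@H](O[Si](C)(C)C(C)(C)C)[C@@H](O[Si](C)(C)C(C)(C)C)[C@@H]2O1
F5 | step 7 | 8α-acetoxy-8a-bromo-5α,6β-bis(tert-butyldimethylsilyloxy)cyclohex-4a(8a)-en-7α-ol | CC(=O)O[C@@H]1C(Br)=C[C@H](O[Si](C)(C)C(C)(C)C)[C@@H](O[Si](C)(C)C(C)(C)C)[C@@H]1O
F6 | step 7 | 8α-acetate of 8 | CC(=O)O[C@@H]1C(Br)=C[C@H](O[Si](C)(C)C(C)(C)C)[C@@H](O[Si](C)(C)C(C)(C)C)[C@@H]1O[Si](C)(C)C(C)(C)C
F7 | step 12 | pinacol enol borate at C8a (O–Bpin in place of Bpin of 10) | CC[Si](CC)(CC)O[C@@H]1C(OB2OC(C)(C)C(C)(C)O2)=C[C@H](O[Si](C)(C)C(C)(C)C)[C@@H](O[Si](C)(C)C(C)(C)C)[C@@H]1O[Si](C)(C)C(C)(C)C
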